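**Plan**

1. Retrosynthesis: the MOM ethers and the C4 ketone are traced back to a 4-silyloxyflavan. The O1–C8a aryl ether of ring C is then cut to a C2 carbinol and a C8a–Cl bond, the C2 carbinol is traced to an aryl ketone, and C3–C4 is cut as an aldol. The ring A aldehyde loses its C4a–CHO, C8–prenyl and C6–CH2CH2O bonds down to 5-chlororesorcinol (1).
2. Forward: ring A is built from 1 by three successive ortho-metalations (ethylene oxide 3, prenyl bromide 7, DMF). It is joined to MOM-protected acetovanillone (from 13) by aldol addition, and ring C is closed last by forming O1–C8a. Oxidation at C4 and removal of the MOM groups finish the synthesis.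
3. Enabling feature: O1–C8a is an aryl ether at the ring A carbon flanked by C8 (prenyl) and C4a, and the ring A oxygens at C5 and C7 are both meta to it. A chlorine at C8a therefore survives the metalations, marks C8a against C5 (the other oxygen-bearing carbon ortho to C4a) and is not deactivated by donor oxygens. The C2 oxygen reaches C8a through a six-membered ring, which is ring C.
4. Stereochemistry: C2, the only stereocentre, is set as S by catalyst-controlled asymmetric transfer hydrogenation of the ring B aryl ketone (step 9). The ring closure never breaks the C2–O bond.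

Key step: step 10

Remark: C4 becomes the ketone in step 12, so compounds 16–20 are carried as mixtures of C4 epimers, with a single configuration at C2 from step 9 onwards.

**Route**

Step 1
Reactants: 1 5-chlororesorcinol
Product: 2 1-chloro-3,5-bis(methoxymethoxy)benzene
Conditions: NaH, MOMCl, DMF, 0 °C → rt
Reagents that add atoms: chloromethyl methyl ether (MOMCl), COCCl
Why: Williamson-type O-alkylation of the two sodium phenoxides with MOMCl should give the bis-acetal, which protects the phenols and supplies the two directing groups for the metalations that follow.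

Step 2
Reactants: 2 1-chloro-3,5-bis(methoxymethoxy)benzene; 3 ethylene oxide
Product: 5 2-[4-chloro-2,6-bis(methoxymethoxy)phenyl]ethan-1-ol, via aryllithium 4 (not isolated)
Conditions: n-BuLi, THF, −20 → 0 °C; ethylene oxide (THF solution), 0 °C → rt; then H2O
Reagents that add atoms: ethylene oxide (3), C1CO1
Why: Directed ortho-metalation should occur at the C–H flanked by both OMOM groups (doubly coordinated, and para to chlorine so that no aryne can form), and the aryllithium then opens ethylene oxide by SN2 epoxide ring-opening to place the two-carbon alcohol chain at the future C6.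

Step 3
Reactants: 5 2-[4-chloro-2,6-bis(methoxymethoxy)phenyl]ethan-1-ol
Product: 6 5-chloro-1,3-bis(methoxymethoxy)-2-[2-(methoxymethoxy)ethyl]benzene
Conditions: NaH, MOMCl, THF, 0 °C → rt
Reagents that add atoms: chloromethyl methyl ether (MOMCl), COCCl
Why: Williamson etherification of the sodium alkoxide with MOMCl masks the primary alcohol, which would otherwise consume the alkyllithium in the next steps, as the same acetal that is removed at the end.

Step 4
Reactants: 6 5-chloro-1,3-bis(methoxymethoxy)-2-[2-(methoxymethoxy)ethyl]benzene; 7 prenyl bromide (1-bromo-3-methylbut-2-ene)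
Product: 10 1-chloro-3,5-bis(methoxymethoxy)-4-[2-(methoxymethoxy)ethyl]-2-(3-methylbut-2-en-1-yl)benzene, via aryllithium 8 (not isolated), via arylcopper 9 (not isolated)
Conditions: s-BuLi, THF, −78 °C; CuBr·SMe2 (1.1 equiv), −78 °C; prenyl bromide, −78 → −20 °C
Reagents that add atoms: prenyl bromide (7), CC(C)=CCBr
Why: Directed ortho-metalation at one of the two equivalent C–H positions between chlorine and OMOM (held at −78 °C so that the ortho-chloro aryllithium does not lose LiCl), transmetalation to the arylcopper and copper-mediated allylic substitution at the primary carbon of prenyl bromide should install the C8 prenyl group.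

Step 5
Reactants: 10 1-chloro-3,5-bis(methoxymethoxy)-4-[2-(methoxymethoxy)ethyl]-2-(3-methylbut-2-en-1-yl)benzene
Product: 12 2-chloro-4,6-bis(methoxymethoxy)-5-[2-(methoxymethoxy)ethyl]-3-(3-methylbut-2-en-1-yl)benzaldehyde, via aryllithium 11 (not isolated)
Conditions: s-BuLi, THF, −78 °C; DMF, −78 → 0 °C; then H2O
Reagents that add atoms: N,N-dimethylformamide (DMF), CN(C)C=O
Why: A second directed ortho-metalation at the only ring C–H left, again between chlorine and OMOM, followed by Bouveault-type formylation with DMF should give the aldehyde carbon that becomes C4, now locked between C5–OMOM and the C8a chlorine.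

Step 6
Reactants: 13 acetovanillone (1-(4-hydroxy-3-methoxyphenyl)ethan-1-one)
Product: 14 1-[3-methoxy-4-(methoxymethoxy)phenyl]ethan-1-one
Conditions: MOMCl, K2CO3, acetone, rt
Reagents that add atoms: chloromethyl methyl ether (MOMCl), COCCl
Why: Williamson O-alkylation of the phenoxide, with a carbonate base too weak to enolise the methyl ketone, protects ring B as the same MOM ether used on ring A.

Step 7
Reactants: 14 1-[3-methoxy-4-(methoxymethoxy)phenyl]ethan-1-one; 12 2-chloro-4,6-bis(methoxymethoxy)-5-[2-(methoxymethoxy)ethyl]-3-(3-methylbut-2-en-1-yl)benzaldehyde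
Product: 16 (3RS)-3-{2-chloro-4,6-bis(methoxymethoxy)-5-[2-(methoxymethoxy)ethyl]-3-(3-methylbut-2-en-1-yl)phenyl}-3-hydroxy-1-[3-methoxy-4-(methoxymethoxy)phenyl]propan-1-one, via lithium enolate 15 (not isolated)
Conditions: LiN(iPr)2 (LDA), THF, −78 °C; then 12, −78 °C; AcOH quench at −78 °C
Reagents that add atoms: none
Why: Crossed aldol addition of the kinetic lithium enolate of methyl ketone 14 to the non-enolisable aldehyde 12 forms the C3–C4 bond, the cold acidic quench guarding against retro-aldol and dehydration; the new C4 carbinol arises as a racemate, which is of no consequence because it is oxidised in step 12.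

Step 8
Reactants: 16 racemic aldol adduct
Product: 17 (3RS)-3-{2-chloro-4,6-bis(methoxymethoxy)-5-[2-(methoxymethoxy)ethyl]-3-(3-methylbut-2-en-1-yl)phenyl}-1-[3-methoxy-4-(methoxymethoxy)phenyl]-3-[(triisopropylsilyl)oxy]propan-1-one
Conditions: TIPSOTf, 2,6-lutidine, CH2Cl2, −78 → 0 °C
Reagents that add atoms: triisopropylsilyl trifluoromethanesulfonate (TIPSOTf), CC(C)[Si](C(C)C)(C(C)C)OS(=O)(=O)C(F)(F)F
Why: Silylation of the secondary alcohol with the silyl triflate and a hindered pyridine base blocks retro-aldol and elimination and keeps the C4 oxygen away from palladium in step 10, triisopropylsilyl being chosen because it migrates between 1,3-related oxygens far less readily than smaller silyl groups.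

Step 9
Reactants: 17 β-silyloxy aryl ketone
Product: 18 (1S,3RS)-3-{2-chloro-4,6-bis(methoxymethoxy)-5-[2-(methoxymethoxy)ethyl]-3-(3-methylbut-2-en-1-yl)phenyl}-1-[3-methoxy-4-(methoxymethoxy)phenyl]-3-[(triisopropylsilyl)oxy]propan-1-ol
Conditions: RuCl[(S,S)-TsDPEN](p-cymene) (2–5 mol%), HCO2H–Et3N (5:2), CH2Cl2, 30 °C
Reagents that add atoms: none
Why: Noyori asymmetric transfer hydrogenation with the (S,S)-TsDPEN ruthenium catalyst delivers hydride to the aryl ketone through the CH/π-organised outer-sphere transition state that gives (S)-carbinols from aryl alkyl ketones, so the C2 stereocentre is set under catalyst control irrespective of the remote racemic C4 centre, while the olefin, the aryl chloride, the silyl ether and the acetals are not touched.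

Step 10
Reactants: 18 (1S)-1-aryl-3-(2-chloroaryl)-3-silyloxypropan-1-ol
Product: 19 (2S,4RS)-2-[3-methoxy-4-(methoxymethoxy)phenyl]-5,7-bis(methoxymethoxy)-6-[2-(methoxymethoxy)ethyl]-8-(3-methylbut-2-en-1-yl)-4-[(triisopropylsilyl)oxy]chromane
Conditions: Pd(OAc)2 (5 mol%), 2-(di-tert-butylphosphino)-1,1'-binaphthyl (6 mol%), Cs2CO3, toluene, 80 °C
Reagents that add atoms: none
Why: Zerovalent palladium, formed from Pd(OAc)2 and the bulky di-tert-butyl(binaphthyl)phosphine, inserts into the C8a–Cl bond of ring A; Cs2CO3 then deprotonates the coordinated C2 hydroxyl, and C–O reductive elimination from the aryl(alkoxo) complex of divalent palladium forms O1–C8a. The closest known reaction type is the Buchwald–Hartwig intramolecular etherification of aryl chlorides and bromides with secondary alcohols, which gives chromans without loss of configuration at the carbinol carbon. Ring C closes as a six-membered ring by reductive elimination from a seven-membered oxapalladacycle, an exo-type closure onto C8a. No stereocentre is created: the C2–O bond is never broken, so the S configuration set in step 9 is carried over unchanged, and C4 remains an epimer mixture. The step needs C–O reductive elimination to beat β-hydride elimination from the alkoxide, which the hindered electron-rich monophosphine should secure, and it needs the C2 oxygen alone to reach palladium, which the silyl ether at C4 secures (a free C4 alkoxide would chelate palladium in a five-membered ring and reduce the C–Cl bond by hydride transfer). Oxidative addition is helped by the C5 and C7 oxygens both being meta to C8a, and the prenyl olefin cannot insert because that would require a four-membered ring.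

Step 11
Reactants: 19 (2S)-4-silyloxyflavan
Product: 20 (2S,4RS)-2-[3-methoxy-4-(methoxymethoxy)phenyl]-5,7-bis(methoxymethoxy)-6-[2-(methoxymethoxy)ethyl]-8-(3-methylbut-2-en-1-yl)chroman-4-ol
Conditions: TBAF, THF, 0 °C → rt
Reagents that add atoms: none
Why: Fluoride-mediated desilylation, driven by Si–F bond formation, frees the C4 hydroxyl without affecting the MOM acetals, the olefin or C2.

Step 12
Reactants: 20 (2S)-flavan-4-ol
Product: 21 (2S)-2-[3-methoxy-4-(methoxymethoxy)phenyl]-5,7-bis(methoxymethoxy)-6-[2-(methoxymethoxy)ethyl]-8-(3-methylbut-2-en-1-yl)chroman-4-one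
Conditions: Dess–Martin periodinane, CH2Cl2, 0 °C → rt
Reagents that add atoms: none
Why: Dess–Martin oxidation converts both C4 epimers into the one flavanone under near-neutral conditions that neither open ring C through the chalcone nor touch the prenyl olefin, so the C2 configuration is kept.

Step 13
Reactants: 21 (2S)-flavanone tetrakis-MOM ether
Product: 22 laxiflorin, (2S)-5,7-dihydroxy-2-(4-hydroxy-3-methoxyphenyl)-6-(2-hydroxyethyl)-8-(3-methylbut-2-en-1-yl)chroman-4-one
Conditions: 3 M HCl, MeOH, 50 °C
Reagents that add atoms: none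
Why: Acid-catalysed transacetalisation with methanol removes the three aryl MOM ethers and the one alkyl MOM ether as dimethoxymethane, under conditions mild enough that the prenyl olefin should not add the C7 phenol and that ring C, stabilised by the hydrogen bond from the C5 hydroxyl to the C4 carbonyl, should not open and epimerise at C2.

**Compound list**

1 | 5-chlororesorcinol | Oc1cc(O)cc(Cl)c1 | starting material
2 | 1-chloro-3,5-bis(methoxymethoxy)benzene | COCOc1cc(Cl)cc(OCOC)c1 | intermediate
3 | ethylene oxide | C1CO1 | starting material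
4 | [4-chloro-2,6-bis(methoxymethoxy)phenyl]lithium (not isolated) | [Li]c1c(OCOC)cc(Cl)cc1OCOC | intermediate
5 | 2-[4-chloro-2,6-bis(methoxymethoxy)phenyl]ethan-1-ol | OCCc1c(OCOC)cc(Cl)cc1OCOC | intermediate
6 | 5-chloro-1,3-bis(methoxymethoxy)-2-[2-(methoxymethoxy)ethyl]benzene | COCOCCc1c(OCOC)cc(Cl)cc1OCOC | intermediate
7 | prenyl bromide (1-bromo-3-methylbut-2-ene) | CC(C)=CCBr | starting material
8 | {6-chloro-2,4-bis(methoxymethoxy)-3-[2-(methoxymethoxy)ethyl]phenyl}lithium (not isolated) | [Li]c1c(Cl)cc(OCOC)c(CCOCOC)c1OCOC | intermediate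
9 | {6-chloro-2,4-bis(methoxymethoxy)-3-[2-(methoxymethoxy)ethyl]phenyl}copper (not isolated) | [Cu]c1c(Cl)cc(OCOC)c(CCOCOC)c1OCOC | intermediate
10 | 1-chloro-3,5-bis(methoxymethoxy)-4-[2-(methoxymethoxy)ethyl]-2-(3-methylbut-2-en-1-yl)benzene | CC(C)=CCc1c(Cl)cc(OCOC)c(CCOCOC)c1OCOC | intermediate
11 | {2-chloro-4,6-bis(methoxymethoxy)-5-[2-(methoxymethoxy)ethyl]-3-(3-methylbut-2-en-1-yl)phenyl}lithium (not isolated) | [Li]c1c(Cl)c(CC=C(C)C)c(OCOC)c(CCOCOC)c1OCOC | intermediate
12 | 2-chloro-4,6-bis(methoxymethoxy)-5-[2-(methoxymethoxy)ethyl]-3-(3-methylbut-2-en-1-yl)benzaldehyde | O=Cc1c(Cl)c(CC=C(C)C)c(OCOC)c(CCOCOC)c1OCOC | intermediate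
13 | acetovanillone (1-(4-hydroxy-3-methoxyphenyl)ethan-1-one) | CC(=O)c1ccc(O)c(OC)c1 | starting material
14 | 1-[3-methoxy-4-(methoxymethoxy)phenyl]ethan-1-one | CC(=O)c1ccc(OCOC)c(OC)c1 | intermediate
15 | lithium enolate of 14 (not isolated) | [Li]OC(=C)c1ccc(OCOC)c(OC)c1 | intermediate
16 | (3RS)-3-{2-chloro-4,6-bis(methoxymethoxy)-5-[2-(methoxymethoxy)ethyl]-3-(3-methylbut-2-en-1-yl)phenyl}-3-hydroxy-1-[3-methoxy-4-(methoxymethoxy)phenyl]propan-1-one | COCOc1ccc(C(=O)CC(O)c2c(Cl)c(CC=C(C)C)c(OCOC)c(CCOCOC)c2OCOC)cc1OC | intermediate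
17 | triisopropylsilyl ether of 16 (C4 epimers) | COCOc1ccc(C(=O)CC(O[Si](C(C)C)(C(C)C)C(C)C)c2c(Cl)c(CC=C(C)C)c(OCOC)c(CCOCOC)c2OCOC)cc1OC | intermediate
18 | (1S,3RS)-3-{2-chloro-4,6-bis(methoxymethoxy)-5-[2-(methoxymethoxy)ethyl]-3-(3-methylbut-2-en-1-yl)phenyl}-1-[3-methoxy-4-(methoxymethoxy)phenyl]-3-[(triisopropylsilyl)oxy]propan-1-ol | COCOc1ccc([C@@H](O)CC(O[Si](C(C)C)(C(C)C)C(C)C)c2c(Cl)c(CC=C(C)C)c(OCOC)c(CCOCOC)c2OCOC)cc1OC | intermediate
19 | (2S,4RS)-2-[3-methoxy-4-(methoxymethoxy)phenyl]-5,7-bis(methoxymethoxy)-6-[2-(methoxymethoxy)ethyl]-8-(3-methylbut-2-en-1-yl)-4-[(triisopropylsilyl)oxy]chromane | COCOc1ccc([C@@H]2CC(O[Si](C(C)C)(C(C)C)C(C)C)c3c(OCOC)c(CCOCOC)c(OCOC)c(CC=C(C)C)c3O2)cc1OC | intermediate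
20 | (2S,4RS)-2-[3-methoxy-4-(methoxymethoxy)phenyl]-5,7-bis(methoxymethoxy)-6-[2-(methoxymethoxy)ethyl]-8-(3-methylbut-2-en-1-yl)chroman-4-ol | COCOc1ccc([C@@H]2CC(O)c3c(OCOC)c(CCOCOC)c(OCOC)c(CC=C(C)C)c3O2)cc1OC | intermediate
21 | (2S)-2-[3-methoxy-4-(methoxymethoxy)phenyl]-5,7-bis(methoxymethoxy)-6-[2-(methoxymethoxy)ethyl]-8-(3-methylbut-2-en-1-yl)chroman-4-one | COCOc1ccc([C@@H]2CC(=O)c3c(OCOC)c(CCOCOC)c(OCOC)c(CC=C(C)C)c3O2)cc1OC | intermediate
22 | laxiflorin, (2S)-5,7-dihydroxy-2-(4-hydroxy-3-methoxyphenyl)-6-(2-hydroxyethyl)-8-(3-methylbut-2-en-1-yl)chroman-4-one | COc1cc([C@@H]2CC(=O)c3c(O)c(CCO)c(O)c(CC=C(C)C)c3O2)ccc1O | target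

**Step count**

Total: 13 steps. Longest linear sequence: 12 steps (steps 1–5 and 7–13); step 6 is a one-step branch.

**Steps most likely to fail, with fallbacks**

Step 10. After oxidative addition, β-hydride elimination from the palladium C2-alkoxide (returning the aryl ketone and a hydrodechlorinated arene) may outrun C–O reductive elimination, or oxidative addition at the doubly ortho-substituted C8a–Cl bond may be too slow. The fallback closes ring C at O1–C2 instead, by SN2 displacement with inversion. It sets out from ketone 17 and returns at 19. Transfer hydrogenation of 17 with the enantiomeric catalyst RuCl[(R,R)-TsDPEN](p-cymene) in HCO2H–Et3N should give the (1R)-alcohol F1. Miyaura borylation of its aryl chloride (Pd2(dba)3, XPhos, B2pin2, KOAc, dioxane, 100 °C; acetate is too weak a base to form the alkoxide) should give the pinacol boronate F2. Oxidation with NaBO3·4H2O in THF–H2O should give the C8a phenol F3. Mitsunobu cyclisation of F3 (PPh3, DIAD, THF, 0 °C) then displaces the activated C2 hydroxyl with the phenol oxygen, turning the R carbinol into the (2S)-flavan 19.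

Step 5. Deprotonation at the benzylic and allylic CH2 of the prenyl group, or loss of LiCl from the ortho-chloro aryllithium to an aryne, may compete with ring metalation. The fallback reverses the order of the last two electrophiles so that no prenyl group is present during a metalation. It sets out from 6 and returns at 12. Metalation of 6 (s-BuLi, THF, −78 °C) and quenching with DMF should give 2-chloro-4,6-bis(methoxymethoxy)-5-[2-(methoxymethoxy)ethyl]benzaldehyde F4. Acetalisation (HC(OMe)3, catalytic PPTS, MeOH, rt) should give its dimethyl acetal F5. Metalation at the last ring C–H (s-BuLi, THF, −78 °C), transmetalation with CuBr·SMe2 and reaction with prenyl bromide 7 should give the prenylated dimethyl acetal F6. Mild hydrolysis (PPTS, acetone–H2O, rt), which the MOM ethers tolerate, releases aldehyde 12.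

Step 7. Reversal of the aldol addition and dehydration of the β-hydroxy ketone to the enone are favoured by the hindered, donor-rich aldehyde. The fallback forms C3–C4 with a more nucleophilic amide enolate and attaches ring B afterwards by acylation. It sets out from 12 and returns at 17. Addition of the lithium enolate of N-methoxy-N-methylacetamide (LiN(iPr)2, THF, −78 °C) to 12 should give the β-hydroxy Weinreb amide F7, which is not prone to retro-aldol. Silylation (TIPSOTf, 2,6-lutidine) gives its triisopropylsilyl ether F8. Separately, commercial 4-bromo-2-methoxyphenol is converted with MOMCl and K2CO3 into 4-bromo-2-methoxy-1-(methoxymethoxy)benzene F9. Bromine–lithium exchange (n-BuLi, THF, −78 °C) gives [3-methoxy-4-(methoxymethoxy)phenyl]lithium F10, whose addition to F8 (Weinreb ketone synthesis) delivers ketone 17.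

**Further compounds**

F1 | step 10 | (1R,3RS)-3-{2-chloro-4,6-bis(methoxymethoxy)-5-[2-(methoxymethoxy)ethyl]-3-(3-methylbut-2-en-1-yl)phenyl}-1-[3-methoxy-4-(methoxymethoxy)phenyl]-3-[(triisopropylsilyl)oxy]propan-1-ol | COCOc1ccc([C@H](O)CC(O[Si](C(C)C)(C(C)C)C(C)C)c2c(Cl)c(CC=C(C)C)c(OCOC)c(CCOCOC)c2OCOC)cc1OC
F2 | step 10 | pinacol boronate of F1 (Bpin in place of Cl at C8a) | COCOc1ccc([C@H](O)CC(O[Si](C(C)C)(C(C)C)C(C)C)c2c(B3OC(C)(C)C(C)(C)O3)c(CC=C(C)C)c(OCOC)c(CCOCOC)c2OCOC)cc1OC
F3 | step 10 | C8a phenol from F2 (OH in place of Bpin) | COCOc1ccc([C@H](O)CC(O[Si](C(C)C)(C(C)C)C(C)C)c2c(O)c(CC=C(C)C)c(OCOC)c(CCOCOC)c2OCOC)cc1OC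
F4 | step 5 | 2-chloro-4,6-bis(methoxymethoxy)-5-[2-(methoxymethoxy)ethyl]benzaldehyde | O=Cc1c(Cl)cc(OCOC)c(CCOCOC)c1OCOC
F5 | step 5 | dimethyl acetal of F4 | COC(OC)c1c(Cl)cc(OCOC)c(CCOCOC)c1OCOC
F6 | step 5 | dimethyl acetal of 12 | COC(OC)c1c(Cl)c(CC=C(C)C)c(OCOC)c(CCOCOC)c1OCOC
F7 | step 7 | (3RS)-3-{2-chloro-4,6-bis(methoxymethoxy)-5-[2-(methoxymethoxy)ethyl]-3-(3-methylbut-2-en-1-yl)phenyl}-3-hydroxy-N-methoxy-N-methylpropanamide | CON(C)C(=O)CC(O)c1c(Cl)c(CC=C(C)C)c(OCOC)c(CCOCOC)c1OCOC
F8 | step 7 | triisopropylsilyl ether of F7 | CON(C)C(=O)CC(O[Si](C(C)C)(C(C)C)C(C)C)c1c(Cl)c(CC=C(C)C)c(OCOC)c(CCOCOC)c1OCOC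
F9 | step 7 | 4-bromo-2-methoxy-1-(methoxymethoxy)benzene | COCOc1ccc(Br)cc1OC
F10 | step 7 | [3-methoxy-4-(methoxymethoxy)phenyl]lithium | [Li]c1ccc(OCOC)c(OC)c1
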